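**Retrosynthetic overview**
1. Last bond: B-alkyl Suzuki coupling (C(sp3)–C(sp2)) between the 9-borabicyclo[3.3.1]nonane adduct of (S)-2-ethenyl-2,8-dimethyl-2H-chromen-6-ol and an (E)-alkenyl bromide that already carries the (R)-butenolide.
2. Chromenol: the 2H-pyran ring is made by ring expansion. A para-(Z-alkenyl)phenol is spiro-etherified oxidatively, then a cationic 1,2-alkenyl shift (dienone–phenol type) turns the five-membered spiro ether into the six-membered ring and gives the free 6-OH and 8-methyl pattern from m-cresol.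
3. C2 stereocentre: asymmetric alkynylation of methyl pyruvate; the ester later becomes the vinyl handle.
4. Butenolide: palladium-catalysed carbonylative lactonisation of a Z-3-iodoallylic alcohol, made from a propargylic alcohol (asymmetric alkynylation of an aldehyde obtained by carboalumination of but-3-yn-1-ol).
5. Ring order: arene bought; pyran ring (step 5) in one branch, butenolide ring (step 12) in the other; the two halves are joined last.

Assumption: the sense of induction in the two zinc-based alkynylations (steps 2 and 10) follows the usual models for these ligand families; if a product proved to be the antipode, the mirror-image ligand would be used.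

**Route**

Step 1
Reactants: 1 3-methylphenol (m-cresol)
Product: 2 4-iodo-3-methylphenol
Conditions: N-iodosuccinimide, p-TsOH·H2O (10 mol%), MeCN, 20 °C; minor 6-iodo isomer removed by crystallisation
Reagents that add atoms: N-iodosuccinimide, O=C1CCC(=O)N1I
Why: Electrophilic aromatic iodination goes mainly para to the hydroxyl group, the most activated and least hindered position.

Step 2
Reactants: 3 methyl pyruvate; 4 ethynyltrimethylsilane
Product: 5 methyl (2R)-2-hydroxy-2-methyl-4-(trimethylsilyl)but-3-ynoate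
Conditions: Zn(O3SCF3)2 (20 mol%), (1S,2S)-3-(tert-butyldimethylsilyloxy)-2-(dimethylamino)-1-(4-nitrophenyl)propan-1-ol (22 mol%), Et3N (30 mol%), toluene, 70 °C, sealed tube
Reagents that add atoms: none
Why: Zinc-catalysed direct asymmetric alkynylation of an α-keto ester, in which the chiral amino alcohol zinc complex binds the chelating keto ester and delivers the acetylide to one face, setting the tertiary carbinol centre.

Step 3
Reactants: 2 4-iodo-3-methylphenol; 5 methyl (2R)-2-hydroxy-2-methyl-4-(trimethylsilyl)but-3-ynoate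
Product: 7 methyl (2R)-2-hydroxy-4-(4-hydroxy-2-methylphenyl)-2-methylbut-3-ynoate, via desilylated alkyne ester 6 (not isolated)
Conditions: Pd(PPh3)2Cl2 (3 mol%), CuI (6 mol%), CsF (2 equiv), Et3N, DMF/H2O (20:1), 45 °C
Reagents that add atoms: none
Why: Fluoride removes the silyl group in situ and the terminal alkyne enters a Sonogashira coupling (sila-Sonogashira), which tolerates the free phenol and tertiary alcohol and does not touch the stereocentre.

Step 4
Reactants: 7 methyl (2R)-2-hydroxy-4-(4-hydroxy-2-methylphenyl)-2-methylbut-3-ynoate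
Product: 8 methyl (2R,3Z)-2-hydroxy-4-(4-hydroxy-2-methylphenyl)-2-methylbut-3-enoate
Conditions: H2 (1 atm), Pd/CaCO3 poisoned with Pb(OAc)2 (Lindlar catalyst), quinoline, EtOAc, 20 °C, stopped after 1.0 equiv H2
Reagents that add atoms: none
Why: Lindlar semi-hydrogenation adds hydrogen syn and gives only the Z-alkene, the geometry the five-membered ring closure of step 5 needs.

Step 5
Reactants: 8 methyl (2R,3Z)-2-hydroxy-4-(4-hydroxy-2-methylphenyl)-2-methylbut-3-enoate
Product: 10 methyl (2R)-6-hydroxy-2,8-dimethyl-2H-chromene-2-carboxylate, via spirodienone 9 (not isolated)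
Conditions: PhI(OAc)2 (1.0 equiv), (CF3)2CHOH, 0 °C, 15 min; then CH2Cl2, BF3·OEt2 (0.5 equiv), −20 °C to 20 °C
Reagents that add atoms: none
Why: Proposed new method: trivalent iodine oxidises the phenol and the tertiary hydroxyl closes onto the ipso carbon (possible only for the Z-alkene) to give spirodienone 9; BF3 activation of the dienone then drives a cationic 1,2-shift of the alkenyl carbon from the spiro centre to the unsubstituted ortho carbon (the cation left behind is an oxocarbenium ion, and a shift to the methyl-bearing carbon is reversible and unproductive), so the five-membered spiro ether expands to the 2H-pyran and aromatisation gives the 6-hydroxy-8-methyl pattern, while the C2–O bond is never broken and the α-ester blocks ionisation, so C2 stays R; the closest known reactions are the PhI(OAc)2 spiro-etherification of para-alkylphenols and the acid-promoted dienone–phenol rearrangement of carbocyclic spiro[4.5]decadienones.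

Step 6
Reactants: 10 methyl (2R)-6-hydroxy-2,8-dimethyl-2H-chromene-2-carboxylate
Product: 12 (2S)-2-ethenyl-2,8-dimethyl-2H-chromen-6-ol, via chromene aldehyde 11 (not isolated)
Conditions: (i-C4H9)2AlH (2.3 equiv), CH2Cl2, −78 °C; then Ph3P=CH2 (from Ph3PCH3Br and KN(SiMe3)2, 3 equiv), THF, −78 °C to 20 °C
Reagents that add atoms: methyltriphenylphosphonium bromide, C[P+](c1ccccc1)(c1ccccc1)c1ccccc1.[Br-]
Why: One-pot reduction/Wittig methylenation, in which the aluminium hemiacetal holds the aldehyde oxidation level until the ylide traps it; the quaternary centre cannot epimerise and its descriptor changes from R to S only because the CIP priorities change.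

Step 7
Reactants: 13 5-bromo-2-methylpent-2-ene; 14 lithium acetylide–ethylenediamine complex
Product: 15 6-methylhept-5-en-1-yne
Conditions: DMSO, 10 °C to 20 °C
Reagents that add atoms: none
Why: SN2 alkylation of lithium acetylide by a primary bromide.

Step 8
Reactants: 16 but-3-yn-1-ol
Product: 18 (3E)-4-bromo-3-methylbut-3-en-1-ol, via alkenylalane 17 (not isolated)
Conditions: Al(CH3)3 (3 equiv), (C5H5)2ZrCl2 (25 mol%), CH2Cl2, −20 °C to 20 °C; then N-bromosuccinimide, THF, −30 °C to 0 °C
Reagents that add atoms: trimethylaluminium, C[Al](C)C; N-bromosuccinimide, O=C1CCC(=O)N1Br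
Why: Negishi zirconium-catalysed carboalumination adds methyl and aluminium syn across the alkyne (methyl on the internal carbon), and bromination of the C–Al bond with retention gives the E-alkenyl bromide.

Step 9
Reactants: 18 (3E)-4-bromo-3-methylbut-3-en-1-ol
Product: 19 (3E)-4-bromo-3-methylbut-3-enal
Conditions: Dess–Martin periodinane, NaHCO3, CH2Cl2, 0 °C to 20 °C; crude aldehyde used at once
Reagents that add atoms: none
Why: Dess–Martin oxidation under buffered, non-basic conditions gives the β,γ-unsaturated aldehyde without moving the double bond into conjugation.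

Step 10
Reactants: 19 (3E)-4-bromo-3-methylbut-3-enal; 15 6-methylhept-5-en-1-yne
Product: 21 (1E,4R)-1-bromo-2,10-dimethylundeca-1,9-dien-5-yn-4-ol, via alkynylzinc 20 (not isolated)
Conditions: 15, Zn(C2H5)2 (2 equiv), toluene, reflux, 1 h; then (S)-1,1'-bi-2-naphthol (40 mol%), Ti(OCH(CH3)2)4 (1 equiv), CH2Cl2, 20 °C; then 19, 20 °C
Reagents that add atoms: none
Why: Binaphthol/titanium-catalysed asymmetric alkynylzinc addition to an aliphatic aldehyde (Pu alkynylation) sets the secondary carbinol, the future C5 of the butenolide, by Si-face delivery in a Lewis-acidic, non-basic medium that spares the sensitive aldehyde.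

Step 11
Reactants: 21 (1E,4R)-1-bromo-2,10-dimethylundeca-1,9-dien-5-yn-4-ol
Product: 23 (1E,4R,5Z)-1-bromo-6-iodo-2,10-dimethylundeca-1,5,9-trien-4-ol, via alkenylalanate 22 (not isolated)
Conditions: NaAlH2(OCH2CH2OCH3)2 (1.5 equiv), THF, 0 °C to 20 °C; then I2 (2 equiv), THF, −78 °C to 0 °C
Reagents that add atoms: iodine, II
Why: Hydroxyl-directed trans-hydroalumination of the propargylic alcohol puts aluminium on the distal carbon cis to the carbinol, and iodinolysis with retention gives the Z-3-iodoallylic alcohol without touching the carbinol centre.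

Step 12
Reactants: 23 (1E,4R,5Z)-1-bromo-6-iodo-2,10-dimethylundeca-1,5,9-trien-4-ol
Product: 24 (5R)-5-[(2E)-3-bromo-2-methylprop-2-en-1-yl]-3-(4-methylpent-3-en-1-yl)furan-2(5H)-one
Conditions: Pd(PPh3)2Cl2 (5 mol%), CO (1 atm), K2CO3 (2 equiv), THF, 20 °C
Reagents that add atoms: carbon monoxide, [C-]#[O+]
Why: Palladium-catalysed carbonylative lactonisation (Stille butenolide synthesis), in which zerovalent palladium inserts into the C–I bond far faster than into the alkenyl C–Br bond, CO inserts and the cis hydroxyl closes the lactone with C5 unchanged.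

Step 13
Reactants: 12 (2S)-2-ethenyl-2,8-dimethyl-2H-chromen-6-ol; 24 (5R)-5-[(2E)-3-bromo-2-methylprop-2-en-1-yl]-3-(4-methylpent-3-en-1-yl)furan-2(5H)-one
Product: 26 tuberatolide B, via alkylborane 25 (not isolated)
Conditions: 9-borabicyclo[3.3.1]nonane (2.3 equiv), THF, 0 °C to 20 °C; then 24, Pd(dppf)Cl2 (dppf = 1,1'-bis(diphenylphosphino)ferrocene, 5 mol%), AsPh3 (10 mol%), K3PO4 (3 M in H2O), DMF, 20–35 °C
Reagents that add atoms: none
Why: 9-Borabicyclo[3.3.1]nonane hydroborates the terminal vinyl group in preference to the cis-disubstituted chromene alkene, and B-alkyl Suzuki–Miyaura coupling with the alkenyl bromide keeps the E geometry, with a mild phosphate base near room temperature to limit epimerisation of the butenolide.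

**Compound list**
1 | 3-methylphenol (m-cresol) | Cc1cccc(O)c1 | starting material
2 | 4-iodo-3-methylphenol | Cc1cc(O)ccc1I | intermediate
3 | methyl pyruvate | COC(=O)C(C)=O | starting material
4 | ethynyltrimethylsilane | C#C[Si](C)(C)C | starting material
5 | methyl (2R)-2-hydroxy-2-methyl-4-(trimethylsilyl)but-3-ynoate | COC(=O)[C@](C)(O)C#C[Si](C)(C)C | intermediate
6 | methyl (2R)-2-hydroxy-2-methylbut-3-ynoate (not isolated) | COC(=O)[C@](C)(O)C#C | intermediate
7 | methyl (2R)-2-hydroxy-4-(4-hydroxy-2-methylphenyl)-2-methylbut-3-ynoate | COC(=O)[C@](C)(O)C#Cc1ccc(O)cc1C | intermediate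
8 | methyl (2R,3Z)-2-hydroxy-4-(4-hydroxy-2-methylphenyl)-2-methylbut-3-enoate | COC(=O)[C@](C)(O)/C=C\c1ccc(O)cc1C | intermediate
9 | methyl (2R)-2,6-dimethyl-8-oxo-1-oxaspiro[4.5]deca-3,6,9-triene-2-carboxylate (not isolated; both configurations at the spiro carbon) | COC(=O)[C@@]1(C)C=CC2(O1)C=CC(=O)C=C2C | intermediate
10 | methyl (2R)-6-hydroxy-2,8-dimethyl-2H-chromene-2-carboxylate | COC(=O)[C@@]1(C)C=Cc2cc(O)cc(C)c2O1 | intermediate
11 | (2R)-6-hydroxy-2,8-dimethyl-2H-chromene-2-carbaldehyde (not isolated) | O=C[C@@]1(C)C=Cc2cc(O)cc(C)c2O1 | intermediate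
12 | (2S)-2-ethenyl-2,8-dimethyl-2H-chromen-6-ol | C=C[C@@]1(C)C=Cc2cc(O)cc(C)c2O1 | intermediate
13 | 5-bromo-2-methylpent-2-ene | CC(C)=CCCBr | starting material
14 | lithium acetylide–ethylenediamine complex | [Li]C#C.NCCN | starting material
15 | 6-methylhept-5-en-1-yne | CC(C)=CCCC#C | intermediate
16 | but-3-yn-1-ol | C#CCCO | starting material
17 | [(1E)-4-(dimethylalumanyloxy)-2-methylbut-1-en-1-yl]dimethylalumane (not isolated) | C[Al](C)OCC/C(C)=C/[Al](C)C | intermediate
18 | (3E)-4-bromo-3-methylbut-3-en-1-ol | OCC/C(C)=C/Br | intermediate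
19 | (3E)-4-bromo-3-methylbut-3-enal | O=CC/C(C)=C/Br | intermediate
20 | ethyl(6-methylhept-5-en-1-yn-1-yl)zinc (not isolated) | CC[Zn]C#CCCC=C(C)C | intermediate
21 | (1E,4R)-1-bromo-2,10-dimethylundeca-1,9-dien-5-yn-4-ol | CC(C)=CCCC#C[C@@H](C/C(C)=C/Br)O | intermediate
22 | sodium (5R)-5-[(2E)-3-bromo-2-methylprop-2-en-1-yl]-2,2-bis(2-methoxyethoxy)-3-(4-methylpent-3-en-1-yl)-2,5-dihydro-1,2-oxaluminol-2-uide (not isolated) | CC(C)=CCCC1=C[C@@H](C/C(C)=C/Br)O[Al-]1(OCCOC)OCCOC.[Na+] | intermediate
23 | (1E,4R,5Z)-1-bromo-6-iodo-2,10-dimethylundeca-1,5,9-trien-4-ol | CC(C)=CCC/C(I)=C/[C@@H](C/C(C)=C/Br)O | intermediate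
24 | (5R)-5-[(2E)-3-bromo-2-methylprop-2-en-1-yl]-3-(4-methylpent-3-en-1-yl)furan-2(5H)-one | CC(C)=CCCC1=C[C@@H](C/C(C)=C/Br)OC1=O | intermediate
25 | 9-{2-[(2S)-6-(9-borabicyclo[3.3.1]nonan-9-yloxy)-2,8-dimethyl-2H-chromen-2-yl]ethyl}-9-borabicyclo[3.3.1]nonane (not isolated) | C[C@]1(CCB2C3CCCC2CCC3)C=Cc2cc(OB3C4CCCC3CCC4)cc(C)c2O1 | intermediate
26 | tuberatolide B, (5R)-5-{(2E)-5-[(2S)-6-hydroxy-2,8-dimethyl-2H-chromen-2-yl]-2-methylpent-2-en-1-yl}-3-(4-methylpent-3-en-1-yl)furan-2(5H)-one | CC(C)=CCCC1=C[C@@H](C/C(C)=C/CC[C@@]2(C)C=Cc3cc(O)cc(C)c3O2)OC1=O | target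

**Step count and risks**

Total steps: 13. Longest linear sequence: 6 steps (2, 3, 4, 5, 6, 13; the branch 8, 9, 10, 11, 12, 13 is equally long).

Three steps most likely to fail:

Step 5, the proposed new oxidative spiro-etherification and ring expansion. The risks are capture of the oxidised phenol by solvent or acetate, migration of oxygen in place of carbon, and over-oxidation of the product if PhI(OAc)2 is left over. The fallback uses known reaction classes and installs the 3,4-double bond last. It sets out from 7 and comes back at 10. Full hydrogenation of 7 (H2, Pd/C, EtOAc) gives methyl (2R)-2-hydroxy-4-(4-hydroxy-2-methylphenyl)-2-methylbutanoate F1. PhI(OAc)2 in (CF3)2CHOH gives the isolable saturated spiro ether methyl (2R)-2,6-dimethyl-8-oxo-1-oxaspiro[4.5]deca-6,9-diene-2-carboxylate F2. BF3·OEt2 effects the classical dienone–phenol rearrangement to methyl (2R)-6-hydroxy-2,8-dimethyl-3,4-dihydro-2H-chromene-2-carboxylate F3. Acetylation (Ac2O, pyridine) gives methyl (2R)-6-acetoxy-2,8-dimethyl-3,4-dihydro-2H-chromene-2-carboxylate F4. Dehydrogenation with DDQ in hot dioxane gives methyl (2R)-6-acetoxy-2,8-dimethyl-2H-chromene-2-carboxylate F5, and K2CO3 in MeOH removes the acetate to give 10.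

Step 10, the asymmetric alkynylation of the enolisable β,γ-unsaturated aldehyde. The risks are double-bond migration, aldol side reactions and modest enantioselectivity. The fallback sets the centre by reduction. It sets out from 19 and 15 and comes back at 21. The lithium acetylide of 15 (n-BuLi, THF, −78 °C) adds to 19 to give racemic (1E)-1-bromo-2,10-dimethylundeca-1,9-dien-5-yn-4-ol F6. Oxidation with MnO2 gives (1E)-1-bromo-2,10-dimethylundeca-1,9-dien-5-yn-4-one F7. Noyori asymmetric transfer hydrogenation of the ynone (RuCl(p-cymene) complex of (R,R)- or (S,S)-N-tosyl-1,2-diphenylethylenediamine, 2-propanol, no added base) returns 21.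

Step 13, the B-alkyl Suzuki coupling in the presence of the base-sensitive butenolide, a free phenol and a less reactive alkenyl bromide. The fallback joins the halves before the lactone exists and forms the lactone last. It sets out from 12 (through 25) and 18 and comes back at 26. Coupling of 25 with 18 under the step 13 conditions gives (2S)-2-[(3E)-6-hydroxy-4-methylhex-3-en-1-yl]-2,8-dimethyl-2H-chromen-6-ol F8. Buffered Dess–Martin oxidation gives (3E)-6-[(2S)-6-hydroxy-2,8-dimethyl-2H-chromen-2-yl]-3-methylhex-3-enal F9. Addition of 20 under the step 10 conditions gives (2S)-2-[(3E,6R)-6-hydroxy-4,12-dimethyltrideca-3,11-dien-7-yn-1-yl]-2,8-dimethyl-2H-chromen-6-ol F10. Hydroalumination with NaAlH2(OCH2CH2OCH3)2 and iodination at −78 °C gives (2S)-2-[(3E,6R,7Z)-6-hydroxy-8-iodo-4,12-dimethyltrideca-3,7,11-trien-1-yl]-2,8-dimethyl-2H-chromen-6-ol F11. Carbonylative lactonisation (Pd(PPh3)2Cl2, CO, K2CO3) gives 26.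

**Further compounds**
F1 | step 5 | methyl (2R)-2-hydroxy-4-(4-hydroxy-2-methylphenyl)-2-methylbutanoate | COC(=O)[C@](C)(O)CCc1ccc(O)cc1C
F2 | step 5 | methyl (2R)-2,6-dimethyl-8-oxo-1-oxaspiro[4.5]deca-6,9-diene-2-carboxylate | COC(=O)[C@@]1(C)CCC2(O1)C=CC(=O)C=C2C
F3 | step 5 | methyl (2R)-6-hydroxy-2,8-dimethyl-3,4-dihydro-2H-chromene-2-carboxylate | COC(=O)[C@@]1(C)CCc2cc(O)cc(C)c2O1
F4 | step 5 | methyl (2R)-6-acetoxy-2,8-dimethyl-3,4-dihydro-2H-chromene-2-carboxylate | COC(=O)[C@@]1(C)CCc2cc(OC(C)=O)cc(C)c2O1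
F5 | step 5 | methyl (2R)-6-acetoxy-2,8-dimethyl-2H-chromene-2-carboxylate | COC(=O)[C@@]1(C)C=Cc2cc(OC(C)=O)cc(C)c2O1
F6 | step 10 | racemic (1E)-1-bromo-2,10-dimethylundeca-1,9-dien-5-yn-4-ol | CC(C)=CCCC#CC(O)C/C(C)=C/Br
F7 | step 10 | (1E)-1-bromo-2,10-dimethylundeca-1,9-dien-5-yn-4-one | CC(C)=CCCC#CC(=O)C/C(C)=C/Br
F8 | step 13 | (2S)-2-[(3E)-6-hydroxy-4-methylhex-3-en-1-yl]-2,8-dimethyl-2H-chromen-6-ol | OCC/C(C)=C/CC[C@@]1(C)C=Cc2cc(O)cc(C)c2O1
F9 | step 13 | (3E)-6-[(2S)-6-hydroxy-2,8-dimethyl-2H-chromen-2-yl]-3-methylhex-3-enal | O=CC/C(C)=C/CC[C@@]1(C)C=Cc2cc(O)cc(C)c2O1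
F10 | step 13 | (2S)-2-[(3E,6R)-6-hydroxy-4,12-dimethyltrideca-3,11-dien-7-yn-1-yl]-2,8-dimethyl-2H-chromen-6-ol | CC(C)=CCCC#C[C@@H](C/C(C)=C/CC[C@@]1(C)C=Cc2cc(O)cc(C)c2O1)O
F11 | step 13 | (2S)-2-[(3E,6R,7Z)-6-hydroxy-8-iodo-4,12-dimethyltrideca-3,7,11-trien-1-yl]-2,8-dimethyl-2H-chromen-6-ol | CC(C)=CCC/C(I)=C/[C@@H](C/C(C)=C/CC[C@@]1(C)C=Cc2cc(O)cc(C)c2O1)O
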